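**Plan**

1. Retrosynthesis (tetralin numbering: C1 carbinol carbon, C4 the naphthyl-bearing carbon, ring A the benzo ring): C4–H is traced back to a C3=C4 double bond; then the C2–C3 ring bond is cut; then ring A–C1 (C1–C2 as a chloroacetyl unit), C4=C3 (methylene from a ketone) and C4–C2' of the naphthalene (aryllithium plus aldehyde).
2. Forward: MOM-protected 8-methoxy-1-naphthol is ortho-lithiated and added to 2-bromo-6-methoxybenzaldehyde; oxidation and methylenation give a 1,1-diarylethylene; Br/Li exchange and chloroacetylation put C1–C2 on ring A; reduction and base give an (R)-oxirane. The saturated ring, the only ring made, is closed in step 7; hydrogenation and MOM removal finish.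
3. Enabling feature: C4 lies between C4a of ring A and C2' of the naphthalene, so C4=C3H2 is a 1,1-diarylethylene whose only open position is C3 and whose radical adduct is doubly benzylic. Ortho to it on ring A, the C1–C2 oxirane can be opened by cobalt at C2 with the C1–O bond intact, and the C2 radical reaches C3 through a six-membered (6-endo) transition state. The event is a cobalt-catalysed, light-driven, redox-neutral isomerisation of the epoxy alkene to a 4-aryl-1,2-dihydronaphthalen-1-ol.
4. Stereochemistry: C1 (S) comes from catalyst-controlled asymmetric transfer hydrogenation of the chloroketone and is carried unchanged through oxirane and ring closure. C4 (R) comes from C1, whose hydroxyl directs iridium-catalysed hydrogenation of C3=C4 to its own face (H cis, naphthyl trans to OH).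

Key step: step 7

Assumption: 8-methoxynaphthalen-1-ol, 2-bromo-6-methoxybenzaldehyde and 2-chloro-N-methoxy-N-methylacetamide are taken as commercial compounds; C4a and C8a are the ring-fusion carbons of ring A and C2' is the naphthalene carbon bonded to C4.

**Route**

Step 1
Reactants: 1 8-methoxynaphthalen-1-ol
Product: 2 1-methoxy-8-(methoxymethoxy)naphthalene
Conditions: NaH, MOMCl, DMF, 0 °C to rt
Reagents that add atoms: chloromethyl methyl ether (MOMCl), COCCl
Why: Williamson-type O-alkylation of the sodium naphthoxide gives the MOM ether, which protects the phenol and is the directing group for the ortho-lithiation of step 2.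

Step 2
Reactants: 2 1-methoxy-8-(methoxymethoxy)naphthalene; 3 2-bromo-6-methoxybenzaldehyde
Product: 5 (2-bromo-6-methoxyphenyl)[8-methoxy-1-(methoxymethoxy)naphthalen-2-yl]methanol (racemic), via 2-naphthyllithium 4 (not isolated)
Conditions: n-BuLi, TMEDA, Et2O, 0 °C to rt; then 3, THF, −78 °C; H2O
Reagents that add atoms: none
Why: Directed ortho-metalation, in which the OMOM group (a stronger director than OMe) steers lithiation to C2 of the naphthalene, is followed by 1,2-addition of the aryllithium to the non-enolisable aldehyde, which at −78 °C should be faster than exchange with the aryl bromide and fixes the C4–C2' bond ortho to oxygen.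

Step 3
Reactants: 5 (2-bromo-6-methoxyphenyl)[8-methoxy-1-(methoxymethoxy)naphthalen-2-yl]methanol
Product: 6 (2-bromo-6-methoxyphenyl)[8-methoxy-1-(methoxymethoxy)naphthalen-2-yl]methanone
Conditions: Dess–Martin periodinane, pyridine, CH2Cl2, rt
Reagents that add atoms: none
Why: Dess–Martin oxidation of a doubly benzylic secondary alcohol to the diaryl ketone runs under pyridine-buffered, non-acidic conditions that the MOM acetal and the aryl bromide should survive.

Step 4
Reactants: 6 (2-bromo-6-methoxyphenyl)[8-methoxy-1-(methoxymethoxy)naphthalen-2-yl]methanone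
Product: 7 2-[1-(2-bromo-6-methoxyphenyl)ethenyl]-8-methoxy-1-(methoxymethoxy)naphthalene
Conditions: Ph3PCH3Br, KOt-Bu, THF, 0 °C to 65 °C
Reagents that add atoms: methyltriphenylphosphonium bromide, C[P+](c1ccccc1)(c1ccccc1)c1ccccc1.[Br-]
Why: Wittig methylenation of a non-enolisable diaryl ketone with the small ylide Ph3P=CH2, the standard entry to 1,1-diarylethylenes, installs C3 as the CH2 terminus.

Step 5
Reactants: 7 2-[1-(2-bromo-6-methoxyphenyl)ethenyl]-8-methoxy-1-(methoxymethoxy)naphthalene; 8 2-chloro-N-methoxy-N-methylacetamide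
Product: 10 2-chloro-1-{3-methoxy-2-[1-(8-methoxy-1-(methoxymethoxy)naphthalen-2-yl)ethenyl]phenyl}ethan-1-one, via aryllithium 9 (not isolated)
Conditions: n-BuLi, THF, −78 °C; then 8, −78 to 0 °C; H2O
Reagents that add atoms: none
Why: Bromine–lithium exchange, which at −78 °C should outrun addition of n-BuLi to the twisted and hindered diarylethylene, is followed by Weinreb ketone synthesis, in which the chelated tetrahedral adduct of 8 stops over-addition and releases the chloromethyl ketone (C1 and C2) on work-up.

Step 6
Reactants: 10 2-chloro-1-{3-methoxy-2-[1-(8-methoxy-1-(methoxymethoxy)naphthalen-2-yl)ethenyl]phenyl}ethan-1-one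
Product: 12 (2R)-2-{3-methoxy-2-[1-(8-methoxy-1-(methoxymethoxy)naphthalen-2-yl)ethenyl]phenyl}oxirane, via (R)-chlorohydrin 11 (not isolated)
Conditions: Cp*RhCl[(S,S)-TsDPEN] (1 mol %), HCO2H/Et3N (5:2), THF, rt; then 2 M aq NaOH, 0 °C to rt
Reagents that add atoms: none
Why: Noyori–Ikariya asymmetric transfer hydrogenation of an aryl chloromethyl ketone sets C1 under catalyst control (the (S,S)-catalyst, the enantiomer that reduces acetophenone to (S)-1-phenylethanol, should add hydride to the same face, which for the chloromethyl ketone is named R), and hydroxide then closes the oxirane by intramolecular Williamson displacement at C2 without touching C1.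

Step 7
Reactants: 12 (2R)-2-{3-methoxy-2-[1-(8-methoxy-1-(methoxymethoxy)naphthalen-2-yl)ethenyl]phenyl}oxirane
Product: 13 (1S)-5-methoxy-4-[8-methoxy-1-(methoxymethoxy)naphthalen-2-yl]-1,2-dihydronaphthalen-1-ol
Conditions: Co(dmgH)2(py)Cl (10 mol %), Zn (30 mol %), i-Pr2NEt (20 mol %), MeCN/MeOH, blue LED (450 nm), rt
Reagents that add atoms: none
Why: Proposed new method: monovalent cobalt (from Co(dmgH)2(py)Cl and zinc) should open the oxirane of 12 by SN2 attack at the CH2 carbon C2 to give a 2-hydroxyalkyl cobaloxime, blue light homolyses its Co–C bond, the primary C2 radical adds to C3, the CH2 end of the 1,1-diarylethylene, and divalent cobalt takes a hydrogen atom from C3 of the resulting doubly benzylic C4 radical, which leaves the C3=C4 double bond and a cobalt hydride that the amine deprotonates back to monovalent cobalt, so that the whole is a redox-neutral isomerisation of 12 to 13. The closest known reaction types are the light-driven cobaloxime-catalysed Heck-type cyclisation of alkyl iodides onto alkenes and the opening of terminal epoxides by monovalent cobalt at the less hindered carbon, known from the cobalt-catalysed isomerisation of epoxides to allylic alcohols; joining the two in one catalytic cycle is the new element. The tetralin ring closes in the 6-endo-trig mode. No stereocentre is made, and C1 keeps the configuration of the (R)-oxirane (named S in 13) because its C–O bond is never broken. The step needs 6-endo and not 5-exo attack, which is secured by C4 being fully substituted and flanked by ring A and the naphthalene so that only C3 is open and the radical formed is doubly benzylic, and it needs cobalt to attack C2 and not the benzylic C1, which is secured by the bulky ortho substituent of ring A that shields C1.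

Step 8
Reactants: 13 (1S)-5-methoxy-4-[8-methoxy-1-(methoxymethoxy)naphthalen-2-yl]-1,2-dihydronaphthalen-1-ol
Product: 14 (1S,4R)-5-methoxy-4-[8-methoxy-1-(methoxymethoxy)naphthalen-2-yl]-1,2,3,4-tetrahydronaphthalen-1-ol
Conditions: [Ir(cod)(PCy3)(py)]PF6 (5 mol %), H2 (1 atm), CH2Cl2, 0 °C to rt
Reagents that add atoms: none
Why: Hydroxyl-directed homogeneous hydrogenation with a cationic iridium catalyst: the C1 hydroxyl binds iridium and hydrogen is delivered to C3=C4 from the face on which the OH stands (the homoallylic cyclohexenol case, as in terpinen-4-ol), so H at C4 should end cis and the naphthyl group trans to OH, which is the (1S,4R) configuration.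

Step 9
Reactants: 14 (1S,4R)-5-methoxy-4-[8-methoxy-1-(methoxymethoxy)naphthalen-2-yl]-1,2,3,4-tetrahydronaphthalen-1-ol
Product: 15 target
Conditions: HCl (cat.), MeOH, rt
Reagents that add atoms: none
Why: Acid-catalysed transacetalisation to methanol removes the MOM group from the peri-crowded naphthol (the freed OH is held by a hydrogen bond to the 8-methoxy oxygen), while the secondary benzylic alcohol, whose ring methoxy group is meta to the C1 side, should not ionise at room temperature.

**Compound list**

1 | 8-methoxynaphthalen-1-ol | COc1cccc2cccc(O)c12 | starting material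
2 | 1-methoxy-8-(methoxymethoxy)naphthalene | COCOc1cccc2cccc(OC)c12 | intermediate
3 | 2-bromo-6-methoxybenzaldehyde | COc1cccc(Br)c1C=O | starting material
4 | [8-methoxy-1-(methoxymethoxy)naphthalen-2-yl]lithium | [Li]c1ccc2cccc(OC)c2c1OCOC | intermediate
5 | (2-bromo-6-methoxyphenyl)[8-methoxy-1-(methoxymethoxy)naphthalen-2-yl]methanol (racemic) | COc1cccc(Br)c1C(O)c1ccc2cccc(OC)c2c1OCOC | intermediate
6 | (2-bromo-6-methoxyphenyl)[8-methoxy-1-(methoxymethoxy)naphthalen-2-yl]methanone | COc1cccc(Br)c1C(=O)c1ccc2cccc(OC)c2c1OCOC | intermediate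
7 | 2-[1-(2-bromo-6-methoxyphenyl)ethenyl]-8-methoxy-1-(methoxymethoxy)naphthalene | COc1cccc(Br)c1C(=C)c1ccc2cccc(OC)c2c1OCOC | intermediate
8 | 2-chloro-N-methoxy-N-methylacetamide | CON(C)C(=O)CCl | starting material
9 | {3-methoxy-2-[1-(8-methoxy-1-(methoxymethoxy)naphthalen-2-yl)ethenyl]phenyl}lithium | [Li]c1cccc(OC)c1C(=C)c1ccc2cccc(OC)c2c1OCOC | intermediate
10 | 2-chloro-1-{3-methoxy-2-[1-(8-methoxy-1-(methoxymethoxy)naphthalen-2-yl)ethenyl]phenyl}ethan-1-one | COc1cccc(C(=O)CCl)c1C(=C)c1ccc2cccc(OC)c2c1OCOC | intermediate
11 | (1R)-2-chloro-1-{3-methoxy-2-[1-(8-methoxy-1-(methoxymethoxy)naphthalen-2-yl)ethenyl]phenyl}ethan-1-ol | COc1cccc([C@@H](O)CCl)c1C(=C)c1ccc2cccc(OC)c2c1OCOC | intermediate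
12 | (2R)-2-{3-methoxy-2-[1-(8-methoxy-1-(methoxymethoxy)naphthalen-2-yl)ethenyl]phenyl}oxirane | COc1cccc([C@@H]2CO2)c1C(=C)c1ccc2cccc(OC)c2c1OCOC | intermediate
13 | (1S)-5-methoxy-4-[8-methoxy-1-(methoxymethoxy)naphthalen-2-yl]-1,2-dihydronaphthalen-1-ol | COc1cccc2c1C(c1ccc3cccc(OC)c3c1OCOC)=CC[C@@H]2O | intermediate
14 | (1S,4R)-5-methoxy-4-[8-methoxy-1-(methoxymethoxy)naphthalen-2-yl]-1,2,3,4-tetrahydronaphthalen-1-ol | COc1cccc2c1[C@@H](c1ccc3cccc(OC)c3c1OCOC)CC[C@@H]2O | intermediate
15 | (1S,4R)-4-(1-hydroxy-8-methoxynaphthalen-2-yl)-5-methoxy-1,2,3,4-tetrahydronaphthalen-1-ol | COc1cccc2c1[C@@H](c1ccc3cccc(OC)c3c1O)CC[C@@H]2O | target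

**Step count and risks**

Total step count: 9. Longest linear sequence: 9 steps (1 to 15).

Risk 1 (step 7). The alkylcobalt intermediate may lose a hydrogen atom from C1 (dehydrocobaltation to the enol and on to the methyl ketone) faster than the C2 radical cyclises, or monovalent cobalt may fail to open the hindered oxirane. The fallback uses known chemistry and replaces the cobalt epoxide opening by a halide-based palladium radical Heck cyclisation. It sets out from 11, which is isolated by leaving out the NaOH treatment of step 6. Silylation (TBSOTf, 2,6-lutidine, CH2Cl2) gives the TBS ether of the chlorohydrin F1. Finkelstein exchange (NaI, 2-butanone, reflux) gives the iodide F2. The visible-light palladium-catalysed alkyl Heck reaction (Pd(OAc)2, Xantphos, Cs2CO3, benzene, blue LED; 6-endo radical addition to the diarylethylene, then β-hydride elimination) gives the TBS ether of the dihydronaphthalenol F3. TBAF in THF then gives 13, where the route is rejoined.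

Risk 2 (step 8). Facial selectivity may be poor if the ether oxygens of the naphthyl group compete with the C1 hydroxyl for iridium, and the acidic iridium hydride may cause loss of water from the 1,2-dihydronaphthalen-1-ol to a naphthalene. The fallback replaces substrate direction by catalyst control and sets out from 13. Silylation (TESCl, imidazole, DMF) gives the triethylsilyl ether of the dihydronaphthalenol F4. Asymmetric hydrogenation with the enantiomer of [Ir(cod)(tBu-PHOX)]BArF matched to the (4R) face (1-aryl-3,4-dihydronaphthalenes are a standard substrate class for such catalysts; H2, CH2Cl2) gives the triethylsilyl ether of the tetralol F5. TBAF gives 14, where the route is rejoined.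

Risk 3 (step 5). n-BuLi or the aryllithium may add to the 1,1-diarylethylene (carbolithiation), or the aryllithium may deprotonate or exchange with the chloroacetamide instead of acylating. The fallback replaces organolithium chemistry by palladium coupling and sets out from 7. Stille coupling with tributyl(1-ethoxyvinyl)stannane (Pd(PPh3)2Cl2, toluene, 100 °C) gives the enol ether F6. NBS in THF/H2O at 0 °C gives the α-bromoketone F7. Corey–Bakshi–Shibata reduction ((R)-methyl oxazaborolidine, catecholborane, toluene, −78 °C) gives the (R)-bromohydrin F8. Aqueous NaOH closes the oxirane 12, where the route is rejoined.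

Further compounds
F1 | step 7 | tert-butyl{(1R)-2-chloro-1-[3-methoxy-2-(1-(8-methoxy-1-(methoxymethoxy)naphthalen-2-yl)ethenyl)phenyl]ethoxy}dimethylsilane | COc1cccc([C@@H](O[Si](C)(C)C(C)(C)C)CCl)c1C(=C)c1ccc2cccc(OC)c2c1OCOC
F2 | step 7 | tert-butyl{(1R)-2-iodo-1-[3-methoxy-2-(1-(8-methoxy-1-(methoxymethoxy)naphthalen-2-yl)ethenyl)phenyl]ethoxy}dimethylsilane | COc1cccc([C@@H](O[Si](C)(C)C(C)(C)C)CI)c1C(=C)c1ccc2cccc(OC)c2c1OCOC
F3 | step 7 | tert-butyl{[(1S)-5-methoxy-4-(8-methoxy-1-(methoxymethoxy)naphthalen-2-yl)-1,2-dihydronaphthalen-1-yl]oxy}dimethylsilane | COc1cccc2c1C(c1ccc3cccc(OC)c3c1OCOC)=CC[C@@H]2O[Si](C)(C)C(C)(C)C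
F4 | step 8 | triethyl{[(1S)-5-methoxy-4-(8-methoxy-1-(methoxymethoxy)naphthalen-2-yl)-1,2-dihydronaphthalen-1-yl]oxy}silane | COc1cccc2c1C(c1ccc3cccc(OC)c3c1OCOC)=CC[C@@H]2O[Si](CC)(CC)CC
F5 | step 8 | triethyl{[(1S,4R)-5-methoxy-4-(8-methoxy-1-(methoxymethoxy)naphthalen-2-yl)-1,2,3,4-tetrahydronaphthalen-1-yl]oxy}silane | COc1cccc2c1[C@@H](c1ccc3cccc(OC)c3c1OCOC)CC[C@@H]2O[Si](CC)(CC)CC
F6 | step 5 | 2-{1-[2-(1-ethoxyethenyl)-6-methoxyphenyl]ethenyl}-8-methoxy-1-(methoxymethoxy)naphthalene | CCOC(=C)c1cccc(OC)c1C(=C)c1ccc2cccc(OC)c2c1OCOC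
F7 | step 5 | 2-bromo-1-{3-methoxy-2-[1-(8-methoxy-1-(methoxymethoxy)naphthalen-2-yl)ethenyl]phenyl}ethan-1-one | COc1cccc(C(=O)CBr)c1C(=C)c1ccc2cccc(OC)c2c1OCOC
F8 | step 5 | (1R)-2-bromo-1-{3-methoxy-2-[1-(8-methoxy-1-(methoxymethoxy)naphthalen-2-yl)ethenyl]phenyl}ethan-1-ol | COc1cccc([C@@H](O)CBr)c1C(=C)c1ccc2cccc(OC)c2c1OCOC
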